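**Retrosynthetic overview**

1. Target 30 ← 29 (desilylation) ← 26 (C13 methylenation of the γ-lactone) ← 25 (lactonisation of O6 onto C12) ← 24 (reduction of the C6 ketone).
2. 24 ← 23: the C3–C4 bond is made by addition of the C3 radical to C4 and β-loss of PhSO2•. The route rests on C4 being the methyl-bearing sp2 carbon of the ring-cis C4=C5 alkene, which is conjugated with C6 once C6 is a ketone and is then the β-carbon of a β-sulfonyl enone.
3. 23 ← ynone 21 + PhSO2Na ← Weinreb amide 19 + MeC≡CMgBr; C7–C8 by a reagent-controlled anti aldol reaction of succinate thioester 13 with β,γ-epoxy aldehyde 11.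
4. 11 ← Z-selective Still–Gennari olefination (C1=C10) of aldehyde 3 with allylated phosphonate 6, Sharpless epoxidation, oxidative cleavage of the allyl group to C8.
5. Ring order: oxirane C1–O–C10 (step 6), ten-membered carbocycle C1–C10 (step 17), γ-lactone O–C6–C7–C11–C12 (step 19).

Key step: step 17

Remark: all intermediates carry germacrane numbers (C1/C10 oxirane carbons, C4=C5, C6 lactone carbinol, C7, C8 acyloxy carbon, C11–C13 lactone arm, C14 = CH2O on C10, C15 = methyl on C4).
Assumption: the boron bromide of step 10 made from (+)-menthone is taken to give the (7R,8R) anti adduct; if it gives the mirror-image anti series, the reagent made from (−)-menthone is used instead.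

**Route**

Step 1
Reactants: 1 1,3-propanediol
Product: 2 3-[(4-methoxybenzyl)oxy]propan-1-ol
Conditions: NaH (1 equiv), 4-MeOC6H4CH2Cl, Bu4NI (cat.), THF–DMF, 0 °C to rt; diol in threefold excess
Reagents that add atoms: 4-methoxybenzyl chloride, COc1ccc(CCl)cc1
Why: Williamson etherification of the mono-alkoxide of the symmetrical diol, used in excess, should give the mono-PMB ether that marks C3 for later conversion into the iodide.

Step 2
Reactants: 2 3-[(4-methoxybenzyl)oxy]propan-1-ol
Product: 3 3-[(4-methoxybenzyl)oxy]propanal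
Conditions: TEMPO (cat.), PhI(OAc)2, CH2Cl2, rt
Reagents that add atoms: none
Why: Oxoammonium (TEMPO) oxidation of the primary alcohol stops at the aldehyde and leaves the PMB ether untouched.

Step 3
Reactants: 4 methyl 2-[bis(2,2,2-trifluoroethoxy)phosphoryl]acetate; 5 allyl bromide
Product: 6 methyl 2-[bis(2,2,2-trifluoroethoxy)phosphoryl]pent-4-enoate (racemic)
Conditions: NaH, THF–DMF, 0 °C; then 5, rt
Reagents that add atoms: none
Why: SN2 C-alkylation of the stabilised phosphonoacetate carbanion with the allylic bromide places C9 and the masked C8 on C10; the stereocentre formed is destroyed in step 4.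

Step 4
Reactants: 6 methyl 2-[bis(2,2,2-trifluoroethoxy)phosphoryl]pent-4-enoate; 3 3-[(4-methoxybenzyl)oxy]propanal
Product: 7 methyl (2Z)-2-allyl-5-[(4-methoxybenzyl)oxy]pent-2-enoate
Conditions: KN(SiMe3)2, 18-crown-6, THF, −78 °C
Reagents that add atoms: none
Why: Still–Gennari olefination: the electron-poor phosphonate with a dissociated potassium ion eliminates from the kinetic adduct and should give the Z enoate, in which the ester carbon C14 is cis to C2.

Step 5
Reactants: 7 methyl (2Z)-2-allyl-5-[(4-methoxybenzyl)oxy]pent-2-enoate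
Product: 8 (2Z)-2-allyl-5-[(4-methoxybenzyl)oxy]pent-2-en-1-ol
Conditions: iBu2AlH (2.2 equiv), CH2Cl2, −78 °C
Reagents that add atoms: none
Why: 1,2-Reduction of the enoate with the aluminium hydride gives the Z allylic alcohol without touching the terminal alkene or the alkene geometry.

Step 6
Reactants: 8 (2Z)-2-allyl-5-[(4-methoxybenzyl)oxy]pent-2-en-1-ol
Product: 9 [(2S,3R)-2-allyl-3-{2-[(4-methoxybenzyl)oxy]ethyl}oxiran-2-yl]methanol
Conditions: Ti(OiPr)4, L-(+)-diethyl tartrate, tBuOOH, 4 Å molecular sieves, CH2Cl2, −20 °C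
Reagents that add atoms: tert-butyl hydroperoxide, CC(C)(C)OO
Why: Sharpless asymmetric epoxidation: the titanium tartrate complex binds the C14 hydroxyl and epoxidises only the allylic C1=C10 alkene, L-(+)-diethyl tartrate delivering oxygen to the face that gives the 2S oxirane (C10 S and C1 R in germacrane numbering), while the Z geometry fixes C2 and C14 cis.

Step 7
Reactants: 9 [(2S,3R)-2-allyl-3-{2-[(4-methoxybenzyl)oxy]ethyl}oxiran-2-yl]methanol
Product: 10 {[(2S,3R)-2-allyl-3-{2-[(4-methoxybenzyl)oxy]ethyl}oxiran-2-yl]methoxy}(tert-butyl)dimethylsilane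
Conditions: TBSCl, imidazole, CH2Cl2, 0 °C to rt
Reagents that add atoms: tert-butyldimethylsilyl chloride, CC(C)(C)[Si](C)(C)Cl
Why: Silylation of the primary C14 alcohol gives an ether that survives every step up to the final fluoride treatment.

Step 8
Reactants: 10 {[(2S,3R)-2-allyl-3-{2-[(4-methoxybenzyl)oxy]ethyl}oxiran-2-yl]methoxy}(tert-butyl)dimethylsilane
Product: 11 2-[(2S,3R)-2-{[(tert-butyldimethylsilyl)oxy]methyl}-3-{2-[(4-methoxybenzyl)oxy]ethyl}oxiran-2-yl]acetaldehyde
Conditions: OsO4 (cat.), NaIO4, 2,6-lutidine, dioxane–H2O, rt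
Reagents that add atoms: sodium periodate, [Na+].[O-]I(=O)(=O)=O (terminal oxidant; the oxygen reaches C8 through catalytic osmium tetroxide, O=[Os](=O)(=O)=O)
Why: Lemieux–Johnson cleavage of the only alkene, buffered with lutidine, unmasks the C8 aldehyde under near-neutral conditions that the β,γ-epoxy aldehyde should tolerate; 11 is used at once.

Step 9
Reactants: 12 monomethyl succinate
Product: 13 S-tert-butyl 4-methoxy-4-oxobutanethioate
Conditions: tBuSH, dicyclohexylcarbodiimide, DMAP (cat.), CH2Cl2, 0 °C to rt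
Reagents that add atoms: 2-methylpropane-2-thiol, CC(C)(C)S
Why: Steglich thioesterification turns the free carboxyl (the later C6) into a thioester that is enolised and later activated in preference to the methyl ester.

Step 10
Reactants: 13 S-tert-butyl 4-methoxy-4-oxobutanethioate; 11 2-[(2S,3R)-2-{[(tert-butyldimethylsilyl)oxy]methyl}-3-{2-[(4-methoxybenzyl)oxy]ethyl}oxiran-2-yl]acetaldehyde
Product: 15 S-tert-butyl (2R,3R)-4-[(2S,3R)-2-{[(tert-butyldimethylsilyl)oxy]methyl}-3-{2-[(4-methoxybenzyl)oxy]ethyl}oxiran-2-yl]-3-hydroxy-2-(2-methoxy-2-oxoethyl)butanethioate, via enol borinate 14 (not isolated)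
Conditions: {[(1R,2R,5S)-2-isopropyl-5-methylcyclohexyl]methyl}2BBr (from (+)-menthone), Et3N, Et2O–CH2Cl2, −78 °C; then 11, −78 to −20 °C; pH 7 buffer, MeOH, H2O2, 0 °C
Reagents that add atoms: none
Why: Boron-mediated anti aldol reaction: the thioester is enolised in preference to the methyl ester to the E(O) enol borinate, which reacts through a closed chair transition state to the 7,8-anti adduct, and the chiral ligands on boron choose the enolate face, so that C7 and C8 are both set R by the reagent and not by the remote oxirane.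

Step 11
Reactants: 15 anti aldol adduct
Product: 16 S-tert-butyl (2R,3R)-4-[(2S,3R)-2-{[(tert-butyldimethylsilyl)oxy]methyl}-3-{2-[(4-methoxybenzyl)oxy]ethyl}oxiran-2-yl]-2-(2-methoxy-2-oxoethyl)-3-[(2-methylpropanoyl)oxy]butanethioate
Conditions: (iPrCO)2O, Et3N, DMAP (cat.), CH2Cl2, 0 °C
Reagents that add atoms: isobutyric anhydride, CC(C)C(=O)OC(=O)C(C)C
Why: DMAP-catalysed acylation installs the C8 isobutyrate of the target at once, so that the C8 hydroxyl cannot lactonise onto the C12 methyl ester.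

Step 12
Reactants: 16 thioester isobutyrate
Product: 17 methyl (3R,4R)-5-[(2S,3R)-2-{[(tert-butyldimethylsilyl)oxy]methyl}-3-{2-[(4-methoxybenzyl)oxy]ethyl}oxiran-2-yl]-3-[methoxy(methyl)carbamoyl]-4-[(2-methylpropanoyl)oxy]pentanoate
Conditions: MeNH(OMe) (3 equiv), AgOCOCF3 (1.2 equiv), THF, 0 °C to rt
Reagents that add atoms: N,O-dimethylhydroxylamine, CNOC
Why: Silver-assisted aminolysis of the tert-butyl thioester: the thiophilic silver salt activates only the thioester, so the Weinreb amide forms while methyl ester, isobutyrate and oxirane stay intact.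

Step 13
Reactants: 17 Weinreb amide (C3 PMB ether)
Product: 18 methyl (3R,4R)-5-[(2S,3R)-2-{[(tert-butyldimethylsilyl)oxy]methyl}-3-(2-hydroxyethyl)oxiran-2-yl]-3-[methoxy(methyl)carbamoyl]-4-[(2-methylpropanoyl)oxy]pentanoate
Conditions: DDQ, CH2Cl2–pH 7 buffer, 0 °C
Reagents that add atoms: none
Why: Oxidative cleavage of the PMB ether by DDQ (hydride abstraction, then hydrolysis of the oxocarbenium ion) frees the C3 hydroxyl and spares silyl ether, esters and oxirane.

Step 14
Reactants: 18 C3 alcohol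
Product: 19 methyl (3R,4R)-5-[(2S,3R)-2-{[(tert-butyldimethylsilyl)oxy]methyl}-3-(2-iodoethyl)oxiran-2-yl]-3-[methoxy(methyl)carbamoyl]-4-[(2-methylpropanoyl)oxy]pentanoate
Conditions: PPh3, I2, imidazole (premixed), CH2Cl2, 0 °C
Reagents that add atoms: iodine, II
Why: Appel-type iodination: the primary alcohol is activated as the alkoxyphosphonium salt and displaced by iodide, at a stage where no Michael acceptor is present.

Step 15
Reactants: 19 iodo Weinreb amide; 20 1-propynylmagnesium bromide
Product: 21 methyl (3R,4R)-3-(but-2-ynoyl)-5-[(2S,3R)-2-{[(tert-butyldimethylsilyl)oxy]methyl}-3-(2-iodoethyl)oxiran-2-yl]-4-[(2-methylpropanoyl)oxy]pentanoate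
Conditions: MeC≡CMgBr (3 equiv), THF, −20 to 0 °C; inverse quench into cold aq NH4Cl
Reagents that add atoms: none
Why: Weinreb ketone synthesis: the alkynyl Grignard reagent adds once and the magnesium chelate holds the tetrahedral intermediate until work-up, while this weakly nucleophilic reagent should leave the esters and the primary iodide alone at 0 °C.

Step 16
Reactants: 21 ynone; 22 sodium benzenesulfinate
Product: 23 methyl (3R,4R)-5-[(2S,3R)-2-{[(tert-butyldimethylsilyl)oxy]methyl}-3-(2-iodoethyl)oxiran-2-yl]-4-[(2-methylpropanoyl)oxy]-3-[(2E)-3-(phenylsulfonyl)but-2-enoyl]pentanoate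
Conditions: PhSO2Na (1.2 equiv), AcOH (1.2 equiv), THF–H2O, 0 °C to rt
Reagents that add atoms: none
Why: Conjugate (sulfa-Michael) addition of the sulfinate to C4 of the ynone and protonation at C5 give the β-sulfonyl enone, which should settle by reversible addition in the E form; the geometry is lost in step 17 and is of no consequence.

Step 17
Reactants: 23 acyclic C3 iodide with β-sulfonyl enone
Product: 24 methyl (1R,4Z,7R,8R,10S)-14-[(tert-butyldimethylsilyl)oxy]-1,10-epoxy-8-(isobutyryloxy)-6-oxo-13-norgermacr-4-en-12-oate (ten-membered ring)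
Conditions: (Me3Si)3SiH (1.3 equiv) and AIBN (0.3 equiv) in PhH by syringe pump over 12 h into 23 (0.002 M) and 2,6-lutidine (2 equiv) in PhH, 80 °C
Reagents that add atoms: none
Why: Proposed new method: the silyl radical abstracts iodine from C3 and the nucleophilic primary radical adds to C4, the β-carbon of the sulfonyl enone, giving a C5 radical stabilised by the C6 ketone that expels PhSO2• by β-scission; this forms C3–C4, restores C4=C5 and carries the chain through hydrogen abstraction from the silane. The closest known reactions are hydride-mediated macrocyclisations of ω-iodoalkyl enones and the intermolecular radical alkenylation of alkyl iodides with β-sulfonyl acceptors; their union in a ten-membered ring closure is not documented. The ring closes in the 10-endo-trig mode, and the trans-oxirane and the three sp2 centres C4–C6 remove part of the transannular strain of the folding chain. No stereocentre is formed; the ring-cis (Z) C4=C5 geometry is expected because reversible addition of PhSO2• to C4 of the product lets the enone settle in the less strained cis form. The step needs cyclisation to outrun reduction of the C3 radical and attack at C4 rather than C5: slow addition keeps the silane very dilute, and the C6 ketone makes C4 the electrophilic terminus and C5 the site of the stabilised radical. 2,6-Lutidine takes up the sulfinic acid so that the oxirane is not opened.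

Step 18
Reactants: 24 macrocyclic enone
Product: 25 methyl (1R,4Z,6R,7S,8R,10S)-14-[(tert-butyldimethylsilyl)oxy]-1,10-epoxy-6-hydroxy-8-(isobutyryloxy)-13-norgermacr-4-en-12-oate
Conditions: (R)-2-methyl-CBS-oxazaborolidine (0.5 equiv), BH3·SMe2 (1.2 equiv), THF, −40 °C; MeOH quench
Reagents that add atoms: none
Why: Corey–Bakshi–Shibata reduction: the ketone binds to the catalyst boron with the alkenyl side C5 taken as the large group and hydride is delivered from the coordinated borane to the face that gives the 6R allylic alcohol, 1,2-reduction being much faster than hydroboration or epoxide opening at this temperature.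

Step 19
Reactants: 25 6R hydroxy ester
Product: 26 (1R,4Z,6R,7R,8R,10S)-14-[(tert-butyldimethylsilyl)oxy]-1,10-epoxy-8-(isobutyryloxy)-13-norgermacr-4-en-12,6-olide
Conditions: 2-hydroxypyridine (cat.), PhMe, 60 °C
Reagents that add atoms: none
Why: Intramolecular transesterification (5-exo-trig lactonisation) of the γ-hydroxy methyl ester under neutral bifunctional catalysis closes the trans-fused γ-lactone without acid, which would trigger transannular opening of the oxirane.

Step 20
Reactants: 26 γ-lactone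
Product: 27 (1R,4Z,6R,7R,8R,10S)-14-[(tert-butyldimethylsilyl)oxy]-13-(dimethylamino)-1,10-epoxy-8-(isobutyryloxy)germacr-4-en-12,6-olide (C11 epimers)
Conditions: LiN(SiMe3)2 (1.15 equiv), THF, −78 °C; then (CH2=NMe2)I, −78 to −20 °C
Reagents that add atoms: N,N-dimethylmethyleneiminium iodide (Eschenmoser's salt), C=[N+](C)C.[I-]
Why: Mannich reaction of the lactone lithium enolate, formed kinetically at the unhindered C11 methylene in preference to the tertiary α-CH of the isobutyrate, with the preformed iminium salt; the configuration of C11 is lost in step 21.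

Step 21
Reactants: 27 Mannich base
Product: 29 (1R,4Z,6R,7R,8R,10S)-14-[(tert-butyldimethylsilyl)oxy]-1,10-epoxy-8-(isobutyryloxy)germacra-4,11(13)-dien-12,6-olide, via trimethylammonium iodide 28 (not isolated)
Conditions: MeI (excess), THF, rt; then aq NaHCO3, CH2Cl2, rt
Reagents that add atoms: none
Why: Quaternisation of the amine and E1cB (Hofmann-type) elimination of trimethylamine under bicarbonate give the exocyclic C11=C13 alkene of the α-methylene lactone.

Step 22
Reactants: 29 silyl-protected α-methylene lactone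
Product: 30 (1R,4Z,6R,7R,8R,10S)-1,10-epoxy-14-hydroxy-8-(isobutyryloxy)germacra-4,11(13)-dien-12,6-olide (CNP0247143.1)
Conditions: Bu4NF, AcOH (1:1), THF, 0 °C to rt
Reagents that add atoms: none
Why: Fluoride cleavage of the primary silyl ether, buffered with acetic acid so that neither conjugate addition to the methylene lactone nor acid-induced transannular opening of the oxirane takes place, frees the C14 hydroxyl.

**Compound list**

1 | 1,3-propanediol | OCCCO | starting material
2 | 3-[(4-methoxybenzyl)oxy]propan-1-ol | COc1ccc(COCCCO)cc1 | intermediate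
3 | 3-[(4-methoxybenzyl)oxy]propanal | COc1ccc(COCCC=O)cc1 | intermediate
4 | methyl 2-[bis(2,2,2-trifluoroethoxy)phosphoryl]acetate | COC(=O)CP(=O)(OCC(F)(F)F)OCC(F)(F)F | starting material
5 | allyl bromide | C=CCBr | starting material
6 | methyl 2-[bis(2,2,2-trifluoroethoxy)phosphoryl]pent-4-enoate (racemic) | COC(=O)C(CC=C)P(=O)(OCC(F)(F)F)OCC(F)(F)F | intermediate
7 | methyl (2Z)-2-allyl-5-[(4-methoxybenzyl)oxy]pent-2-enoate | COC(=O)/C(CC=C)=C\CCOCc1ccc(OC)cc1 | intermediate
8 | (2Z)-2-allyl-5-[(4-methoxybenzyl)oxy]pent-2-en-1-ol | OC/C(CC=C)=C\CCOCc1ccc(OC)cc1 | intermediate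
9 | [(2S,3R)-2-allyl-3-{2-[(4-methoxybenzyl)oxy]ethyl}oxiran-2-yl]methanol | C=CC[C@@]1(CO)O[C@@H]1CCOCc1ccc(OC)cc1 | intermediate
10 | {[(2S,3R)-2-allyl-3-{2-[(4-methoxybenzyl)oxy]ethyl}oxiran-2-yl]methoxy}(tert-butyl)dimethylsilane | C=CC[C@@]1(CO[Si](C)(C)C(C)(C)C)O[C@@H]1CCOCc1ccc(OC)cc1 | intermediate
11 | 2-[(2S,3R)-2-{[(tert-butyldimethylsilyl)oxy]methyl}-3-{2-[(4-methoxybenzyl)oxy]ethyl}oxiran-2-yl]acetaldehyde | O=CC[C@@]1(CO[Si](C)(C)C(C)(C)C)O[C@@H]1CCOCc1ccc(OC)cc1 | intermediate
12 | monomethyl succinate | COC(=O)CCC(=O)O | starting material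
13 | S-tert-butyl 4-methoxy-4-oxobutanethioate | COC(=O)CCC(=O)SC(C)(C)C | intermediate
14 | E(O) enol borinate of 13 (O–B trans to the CH2CO2Me group; CIP 3Z): methyl 4-(tert-butylsulfanyl)-4-{[bis({[(1R,2R,5S)-2-isopropyl-5-methylcyclohexyl]methyl})boranyl]oxy}but-3-enoate | COC(=O)C/C=C(\SC(C)(C)C)OB(C[C@@H]1C[C@@H](C)CC[C@@H]1C(C)C)C[C@@H]1C[C@@H](C)CC[C@@H]1C(C)C | intermediate (not isolated)
15 | S-tert-butyl (2R,3R)-4-[(2S,3R)-2-{[(tert-butyldimethylsilyl)oxy]methyl}-3-{2-[(4-methoxybenzyl)oxy]ethyl}oxiran-2-yl]-3-hydroxy-2-(2-methoxy-2-oxoethyl)butanethioate | CC(C)(C)SC(=O)[C@H](CC(=O)OC)[C@H](O)C[C@@]1(CO[Si](C)(C)C(C)(C)C)O[C@@H]1CCOCc1ccc(OC)cc1 | intermediate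
16 | 3-O-isobutyrate of 15 | CC(C)(C)SC(=O)[C@H](CC(=O)OC)[C@H](OC(=O)C(C)C)C[C@@]1(CO[Si](C)(C)C(C)(C)C)O[C@@H]1CCOCc1ccc(OC)cc1 | intermediate
17 | methyl (3R,4R)-5-[(2S,3R)-2-{[(tert-butyldimethylsilyl)oxy]methyl}-3-{2-[(4-methoxybenzyl)oxy]ethyl}oxiran-2-yl]-3-[methoxy(methyl)carbamoyl]-4-[(2-methylpropanoyl)oxy]pentanoate | CON(C)C(=O)[C@H](CC(=O)OC)[C@H](OC(=O)C(C)C)C[C@@]1(CO[Si](C)(C)C(C)(C)C)O[C@@H]1CCOCc1ccc(OC)cc1 | intermediate
18 | 3-(2-hydroxyethyl)oxirane analogue of 17 | CON(C)C(=O)[C@H](CC(=O)OC)[C@H](OC(=O)C(C)C)C[C@@]1(CO[Si](C)(C)C(C)(C)C)O[C@@H]1CCO | intermediate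
19 | 3-(2-iodoethyl)oxirane analogue of 17 | CON(C)C(=O)[C@H](CC(=O)OC)[C@H](OC(=O)C(C)C)C[C@@]1(CO[Si](C)(C)C(C)(C)C)O[C@@H]1CCI | intermediate
20 | 1-propynylmagnesium bromide | CC#C[Mg]Br | starting material
21 | methyl (3R,4R)-3-(but-2-ynoyl)-5-[(2S,3R)-2-{[(tert-butyldimethylsilyl)oxy]methyl}-3-(2-iodoethyl)oxiran-2-yl]-4-[(2-methylpropanoyl)oxy]pentanoate | CC#CC(=O)[C@H](CC(=O)OC)[C@H](OC(=O)C(C)C)C[C@@]1(CO[Si](C)(C)C(C)(C)C)O[C@@H]1CCI | intermediate
22 | sodium benzenesulfinate | [Na+].[O-]S(=O)c1ccccc1 | starting material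
23 | methyl (3R,4R)-5-[(2S,3R)-2-{[(tert-butyldimethylsilyl)oxy]methyl}-3-(2-iodoethyl)oxiran-2-yl]-4-[(2-methylpropanoyl)oxy]-3-[(2E)-3-(phenylsulfonyl)but-2-enoyl]pentanoate | C/C(=C\C(=O)[C@H](CC(=O)OC)[C@H](OC(=O)C(C)C)C[C@@]1(CO[Si](C)(C)C(C)(C)C)O[C@@H]1CCI)S(=O)(=O)c1ccccc1 | intermediate
24 | methyl (1R,4Z,7R,8R,10S)-14-[(tert-butyldimethylsilyl)oxy]-1,10-epoxy-8-(isobutyryloxy)-6-oxo-13-norgermacr-4-en-12-oate | C/C1=C/C(=O)[C@H](CC(=O)OC)[C@H](OC(=O)C(C)C)C[C@@]2(CO[Si](C)(C)C(C)(C)C)O[C@@H]2CC1 | intermediate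
25 | methyl (1R,4Z,6R,7S,8R,10S)-14-[(tert-butyldimethylsilyl)oxy]-1,10-epoxy-6-hydroxy-8-(isobutyryloxy)-13-norgermacr-4-en-12-oate | C/C1=C/[C@@H](O)[C@H](CC(=O)OC)[C@H](OC(=O)C(C)C)C[C@@]2(CO[Si](C)(C)C(C)(C)C)O[C@@H]2CC1 | intermediate
26 | (1R,4Z,6R,7R,8R,10S)-14-[(tert-butyldimethylsilyl)oxy]-1,10-epoxy-8-(isobutyryloxy)-13-norgermacr-4-en-12,6-olide | C1C(=O)O[C@@H]2/C=C(/C)CC[C@H]3O[C@]3(CO[Si](C)(C)C(C)(C)C)C[C@@H](OC(=O)C(C)C)[C@@H]12 | intermediate
27 | 13-(dimethylamino) Mannich base of 26 (C11 epimers) | CN(C)CC1C(=O)O[C@@H]2/C=C(/C)CC[C@H]3O[C@]3(CO[Si](C)(C)C(C)(C)C)C[C@@H](OC(=O)C(C)C)[C@@H]12 | intermediate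
28 | N-methyl ammonium iodide of 27 | C[N+](C)(C)CC1C(=O)O[C@@H]2/C=C(/C)CC[C@H]3O[C@]3(CO[Si](C)(C)C(C)(C)C)C[C@@H](OC(=O)C(C)C)[C@@H]12.[I-] | intermediate (not isolated)
29 | (1R,4Z,6R,7R,8R,10S)-14-[(tert-butyldimethylsilyl)oxy]-1,10-epoxy-8-(isobutyryloxy)germacra-4,11(13)-dien-12,6-olide | C=C1C(=O)O[C@@H]2/C=C(/C)CC[C@H]3O[C@]3(CO[Si](C)(C)C(C)(C)C)C[C@@H](OC(=O)C(C)C)[C@@H]12 | intermediate
30 | (1R,4Z,6R,7R,8R,10S)-1,10-epoxy-14-hydroxy-8-(isobutyryloxy)germacra-4,11(13)-dien-12,6-olide (CNP0247143.1) | C=C1C(=O)O[C@@H]2/C=C(/C)CC[C@H]3O[C@]3(CO)C[C@@H](OC(=O)C(C)C)[C@@H]12 | target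

**Step count**

Total: 22 steps. Longest linear sequence: 20 steps (from 1 through steps 1, 2, 4–8 and 10–22).

**Steps most likely to fail**

1. Step 17 (proposed new method). The ten-membered closure onto a fully substituted C4 may be too slow. The C3 radical could then be reduced by the silane, attack the less hindered C5, or abstract hydrogen from C14 through a six-membered transition state, after which the oxiranylcarbinyl radical opens the oxirane. Equilibration to the Z enone may also stay incomplete.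
 Fallback (known chemistry, ring closure moved to C4=C5 by ring-closing metathesis): it sets out from 19. Coupling of the primary iodide with (CH2=CMe)2CuLi (Et2O–THF, −78 to −30 °C) would give the isopropenyl-extended Weinreb amide F1. CH2=CHMgBr (THF, −40 °C, cold acidic quench) would convert F1 into the vinyl ketone F2. Ring-closing metathesis of F2 with the second-generation Hoveyda–Grubbs catalyst (PhMe, 80 °C, 0.001 M, ethylene swept out) would join the vinyl ketone and the 1,1-disubstituted alkene to the ring-cis enone and come back to the route at 24.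

2. Step 10. Facial control and enolate geometry may erode because the γ-ester of the succinate can coordinate boron, and the β,γ-epoxy aldehyde may open to the γ-hydroxy enal before C–C bond formation.
 Fallback (Evans syn aldol reaction followed by inversion at C8): it sets out from 11 and 12 and returns at 17. Acylation of lithiated (4R)-4-benzyl-1,3-oxazolidin-2-one with the mixed pivalic anhydride of 12 would give the imide F3. Its dibutylboron enolate (Bu2BOTf, iPr2NEt, CH2Cl2, −78 °C) should add to 11 to give the syn adduct F4, with C7 as required and C8 epimeric. Transamidation with AlMe3 and MeNH(OMe)·HCl would give the β-hydroxy Weinreb amide F5. Mitsunobu esterification with isobutyric acid (PPh3, DIAD, PhMe, 0 °C) should invert C8 and give 17.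

3. Step 18. Hydride delivery may go to the wrong face, because the folded macrocycle and not the catalyst may decide which face of the C6 ketone is open, and the assignment of the large group in the catalyst model is uncertain for this enone.
 Fallback (substrate-controlled reduction followed by inversion): it sets out from 24 and returns at 25. Luche reduction (NaBH4, CeCl3·7H2O, MeOH, −78 °C), with hydride delivered from the ring periphery, would give the 6S alcohol F6. Mitsunobu reaction with formic acid (PPh3, DIAD) should invert C6 to the 6R formate F7. Mild methanolysis (KHCO3, MeOH, 0 °C), which removes a formate much faster than the isobutyrate, would give 25.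

Further compounds
F1 | step 17 | methyl (3R,4R)-5-[(2S,3R)-2-{[(tert-butyldimethylsilyl)oxy]methyl}-3-(3-methylbut-3-en-1-yl)oxiran-2-yl]-3-[methoxy(methyl)carbamoyl]-4-[(2-methylpropanoyl)oxy]pentanoate | CON(C)C(=O)[C@H](CC(=O)OC)[C@H](OC(=O)C(C)C)C[C@@]1(CO[Si](C)(C)C(C)(C)C)O[C@@H]1CCC(C)=C
F2 | step 17 | methyl (3R,4R)-3-acryloyl-5-[(2S,3R)-2-{[(tert-butyldimethylsilyl)oxy]methyl}-3-(3-methylbut-3-en-1-yl)oxiran-2-yl]-4-[(2-methylpropanoyl)oxy]pentanoate | C=CC(=O)[C@H](CC(=O)OC)[C@H](OC(=O)C(C)C)C[C@@]1(CO[Si](C)(C)C(C)(C)C)O[C@@H]1CCC(C)=C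
F3 | step 10 | (4R)-4-benzyl-3-(4-methoxy-4-oxobutanoyl)-1,3-oxazolidin-2-one | COC(=O)CCC(=O)N1[C@H](Cc2ccccc2)COC1=O
F4 | step 10 | methyl (3R,4S)-3-{[(4R)-4-benzyl-2-oxo-1,3-oxazolidin-3-yl]carbonyl}-5-[(2S,3R)-2-{[(tert-butyldimethylsilyl)oxy]methyl}-3-{2-[(4-methoxybenzyl)oxy]ethyl}oxiran-2-yl]-4-hydroxypentanoate | O=C1OC[C@@H](Cc2ccccc2)N1C(=O)[C@H](CC(=O)OC)[C@@H](O)C[C@@]3(CO[Si](C)(C)C(C)(C)C)O[C@@H]3CCOCc3ccc(OC)cc3
F5 | step 10 | methyl (3R,4S)-5-[(2S,3R)-2-{[(tert-butyldimethylsilyl)oxy]methyl}-3-{2-[(4-methoxybenzyl)oxy]ethyl}oxiran-2-yl]-4-hydroxy-3-[methoxy(methyl)carbamoyl]pentanoate | CON(C)C(=O)[C@H](CC(=O)OC)[C@@H](O)C[C@@]1(CO[Si](C)(C)C(C)(C)C)O[C@@H]1CCOCc1ccc(OC)cc1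
F6 | step 18 | methyl (1R,4Z,6S,7S,8R,10S)-14-[(tert-butyldimethylsilyl)oxy]-1,10-epoxy-6-hydroxy-8-(isobutyryloxy)-13-norgermacr-4-en-12-oate | C/C1=C/[C@H](O)[C@H](CC(=O)OC)[C@H](OC(=O)C(C)C)C[C@@]2(CO[Si](C)(C)C(C)(C)C)O[C@@H]2CC1
F7 | step 18 | methyl (1R,4Z,6R,7R,8R,10S)-14-[(tert-butyldimethylsilyl)oxy]-1,10-epoxy-6-(formyloxy)-8-(isobutyryloxy)-13-norgermacr-4-en-12-oate | C/C1=C/[C@@H](OC=O)[C@H](CC(=O)OC)[C@H](OC(=O)C(C)C)C[C@@]2(CO[Si](C)(C)C(C)(C)C)O[C@@H]2CC1
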